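## Retrosynthetic overview

1. Drimane numbering is used: ring A = C1–C5 + C10, ring B = C5–C10, C11 = CH2O, C12 = exocyclic CH2. The last bond made is C11–O (Mitsunobu, umbelliferone). C8=C12 is traced back to a C8 ketone through enol triflate, Me3SiCH2 coupling and desilylative deconjugation, which also resets C9.
2. Key disconnection: ring B of keto ester 17, C8(=O)–C7=C6–C5H–C10–C9, is a cyclobut-2-enone (C5, C6, C7, C8). The C9=C10 alkene is inserted into its C5–C8 bond by 4π opening to a vinylketene and intramolecular [4+2]. Ring A (tether C1–C4) closes in the same step.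
3. Enabling feature: in ring B the sp2 chain C8–C7=C6 ends at the methine C5, so C5 and C8 sit 1,4 across a cis C6=C7 bond (vinylketene retron). C9, C10, C11, C1–C4 and the three methyl groups form an (E)-geranate chain; its C11 ester activates C9=C10 and its E geometry encodes the C9/C10 relation.
4. Precursor 15 has one controlling stereocentre, C3, set by a catalytic asymmetric reverse prenylation that also builds quaternary C4. Its ring comes from a ketene/ethoxyacetylene [2+2] and a carbonyl transposition.
5. Order of rings: cyclobutenone (step 6), then rings A and B together (step 8). The coumarin is bought and attached last.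

Key step: step 8

Assumption: methyl geranate is used as the pure E isomer, and (R)-SEGPHOS is taken to be the ligand antipode that delivers (6R)-5; should the catalyst show the opposite sense, (S)-SEGPHOS is used and nothing else changes.

## Route

Step 1
Reactants: 1 methyl geranate [methyl (2E)-3,7-dimethylocta-2,6-dienoate]
Product: 3 methyl (2E)-3-methyl-6-oxohex-2-enoate, via ozonide 2 (not isolated)
Conditions: O3 (1.0 equiv, Sudan Red 7B end-point), CH2Cl2, −78 °C; then Me2S, −78 °C → rt
Reagents that add atoms: ozone, [O-][O+]=O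
Why: Chemoselective ozonolysis (Criegee mechanism): the electron-rich trisubstituted 6,7-alkene reacts far faster with electrophilic ozone than the ester-deactivated 2,3-alkene, whose E geometry stays untouched, and Me2S reduces the ozonide.

Step 2
Reactants: 3 methyl (2E)-3-methyl-6-oxohex-2-enoate; 4 3-methylbuta-1,2-diene (1,1-dimethylallene)
Product: 5 methyl (2E,6R)-6-hydroxy-3,7,7-trimethylnona-2,8-dienoate
Conditions: [Ir(cod)Cl]2 (2.5 mol %), (R)-SEGPHOS (5 mol %), 3-nitrobenzoic acid (10 mol %), allyl acetate (10 mol %), Cs2CO3 (20 mol %), i-PrOH (4 equiv), PhMe, sealed tube, 60 °C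
Reagents that add atoms: none
Why: Iridium-catalysed transfer-hydrogenative carbonyl reverse prenylation: hydrometallation of the allene gives a prenyl-iridium species that adds to the aldehyde through its tertiary terminus in a closed chair transition state, so quaternary C4 and the C3 carbinol form together and the chiral bisphosphine sets (6R), which is C3 of the target.

Step 3
Reactants: 5 methyl (2E,6R)-6-hydroxy-3,7,7-trimethylnona-2,8-dienoate
Product: 6 methyl (2E,6R)-3,7,7-trimethyl-6-(pivaloyloxy)nona-2,8-dienoate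
Conditions: PivCl, DMAP (0.2 equiv), pyridine, 50 °C
Reagents that add atoms: pivaloyl chloride, CC(C)(C)C(=O)Cl
Why: DMAP-catalysed acylation; the pivalate is not nucleophilic toward the later acid chloride and ketene (a silyl ether in this γ-position could lactonise), resists the Grignard reagent of step 10 and falls off in the hydride step 12.

Step 4
Reactants: 6 methyl (2E,6R)-3,7,7-trimethyl-6-(pivaloyloxy)nona-2,8-dienoate
Product: 8 methyl (2E,6R)-9-hydroxy-3,7,7-trimethyl-6-(pivaloyloxy)non-2-enoate, via alkylborane 7 (not isolated)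
Conditions: 9-BBN (1.3 equiv), THF, 0 °C → rt; then 30 % H2O2, aq. NaOAc, 0 °C → rt
Reagents that add atoms: 9-borabicyclo[3.3.1]nonane, [H]B1C2CCCC1CCC2 (boron and ring only in 7); hydrogen peroxide, OO
Why: Anti-Markovnikov hydroboration–oxidation: 9-BBN adds only to the terminal vinyl group, with boron on the CH2 terminus away from the quaternary carbon, the trisubstituted enoate is inert, and buffered peroxide spares both esters.

Step 5
Reactants: 8 methyl (2E,6R)-9-hydroxy-3,7,7-trimethyl-6-(pivaloyloxy)non-2-enoate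
Product: 9 (4R,7E)-9-methoxy-3,3,7-trimethyl-9-oxo-4-(pivaloyloxy)non-7-enoic acid
Conditions: TEMPO (0.2 equiv), PhI(OAc)2 (2.5 equiv), MeCN/H2O 1:1, rt
Reagents that add atoms: water, O
Why: Oxoammonium (TEMPO/PhI(OAc)2) oxidation of the primary alcohol through the aldehyde hydrate to the acid, under nearly neutral conditions that leave the alkene, both esters and C3 untouched.

Step 6
Reactants: 9 (4R,7E)-9-methoxy-3,3,7-trimethyl-9-oxo-4-(pivaloyloxy)non-7-enoic acid; 10 ethoxyacetylene
Product: 13 methyl (2E,6R)-7-(2-ethoxy-4-oxocyclobut-2-en-1-yl)-3,7-dimethyl-6-(pivaloyloxy)oct-2-enoate (both epimers at the sp3 ring carbon), via acid chloride 11 (not isolated), via ketene 12 (not isolated)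
Conditions: (COCl)2, DMF (cat.), CH2Cl2, 0 °C → rt, evaporate; then 10 (3 equiv), Et3N (1.5 equiv, slow addition), Et2O, rt → 35 °C
Reagents that add atoms: oxalyl chloride, O=C(Cl)C(=O)Cl (chlorine only in 11)
Why: Dehydrochlorination gives the tert-alkyl-substituted ketene 12, which is slow to dimerise and undergoes the ketene–ynol ether [2+2] cycloaddition with the usual regiochemistry (ketene carbonyl carbon to the unsubstituted alkyne carbon); the new ring stereocentre (C5) forms as a mixture that is erased in step 8.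

Step 7
Reactants: 13 methyl (2E,6R)-7-(2-ethoxy-4-oxocyclobut-2-en-1-yl)-3,7-dimethyl-6-(pivaloyloxy)oct-2-enoate
Product: 15 methyl (2E,6R)-3,7-dimethyl-7-(4-oxocyclobut-2-en-1-yl)-6-(pivaloyloxy)oct-2-enoate (both epimers at the sp3 ring carbon), via cyclobutenol 14 (not isolated)
Conditions: NaBH4, CeCl3·7H2O, MeOH, −20 → 0 °C; extractive work-up; then 1 M HCl, THF, 0 °C → rt
Reagents that add atoms: water, O
Why: Luche 1,2-reduction of the strained vinylogous ester carbonyl (enoate and pivalate inert), followed by acid hydrolysis of the β-alkoxy allylic alcohol, a Stork–Danheiser-type carbonyl transposition, moves the carbonyl to C8 and removes the ethoxy group.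

Step 8
Reactants: 15 methyl (2E,6R)-3,7-dimethyl-7-(4-oxocyclobut-2-en-1-yl)-6-(pivaloyloxy)oct-2-enoate
Product: 17 methyl (1S,4aS,6R,8aR)-5,5,8a-trimethyl-2-oxo-6-(pivaloyloxy)-1,2,4a,5,6,7,8,8a-octahydronaphthalene-1-carboxylate, via vinylketene 16 (not isolated)
Conditions: PhMe (0.005 M), BHT (5 mol %), sealed tube, 130 °C
Reagents that add atoms: none
Why: Proposed new method: on heating, the four-membered ring of 15 opens by conrotatory 4π electrocyclic cleavage of its C5–C8 bond to the vinylketene 16, and the C5=C6–C7=C8 diene unit of 16 then adds across the tethered C9=C10 enoate, so that two alkene carbons are inserted into the former C5–C8 bond and the cyclobutenone (C5–C8) is expanded by two atoms to the cyclohexenone ring B. The closest known reaction types are the thermal cyclobutenone–vinylketene opening exploited in benzannulations and the intermolecular Diels–Alder reaction of silyl-stabilised vinylketenes with electron-poor alkenes, which joins the vinyl terminus to the acceptor β-carbon and the ketene carbon to the α-carbon exactly as required here; new is the intramolecular capture of a non-stabilised vinylketene by a β,β-disubstituted enoate. Ring B closes by the concerted suprafacial [4+2] union C5–C10 plus C8–C9, and ring A closes in the same event through the C5–C10 bond as the six-membered, chair-like tether ring of a type 1 intramolecular Diels–Alder reaction. C5 and C10 should come out trans because the E-enoate places ester and C10 methyl endo in the chair transition state and because the axial methyl of the C4 gem-dimethyl group always meets an axial group on C10, which is smallest (CH3 instead of C9) in the trans array; their absolute sense follows from the C3 pivaloyloxy group taking the equatorial site of that chair, and C9 follows from the E geometry by suprafacial addition (ester cis to the C10 methyl, which is also the equatorial, thermodynamic position of this enolisable centre). The step needs outward torquoselectivity, which the bulky tertiary C4 substituent secures (only the E-vinylketene can reach the alkene, and both C5 epimers of 15 converge), and [4+2] over [2+2] periselectivity, which is secured because the electron-poor alkene is a poor ketenophile and a [2+2] adduct would hold an E-alkene in an eight-membered ring. Unproductive 16 recloses to 15, so high dilution keeps the ketene concentration low and suppresses dimerisation.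

Step 9
Reactants: 17 methyl (1S,4aS,6R,8aR)-5,5,8a-trimethyl-2-oxo-6-(pivaloyloxy)-1,2,4a,5,6,7,8,8a-octahydronaphthalene-1-carboxylate
Product: 18 methyl (4aS,6R,8aR)-5,5,8a-trimethyl-6-(pivaloyloxy)-2-{[(trifluoromethyl)sulfonyl]oxy}-4a,5,6,7,8,8a-hexahydronaphthalene-1-carboxylate
Conditions: Tf2O (1.2 equiv), i-Pr2NEt (1.5 equiv), CH2Cl2, −78 → 0 °C
Reagents that add atoms: trifluoromethanesulfonic anhydride, O=S(=O)(OS(=O)(=O)C(F)(F)F)C(F)(F)F
Why: O-Sulfonylation of the β-keto ester enol (C9–H is by far the most acidic proton) gives the alkenyl triflate regiospecifically between C8 and C9; the C9 stereocentre is deliberately erased here and reset in step 11, while C5 and C10 are not touched.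

Step 10
Reactants: 18 methyl (4aS,6R,8aR)-5,5,8a-trimethyl-6-(pivaloyloxy)-2-{[(trifluoromethyl)sulfonyl]oxy}-4a,5,6,7,8,8a-hexahydronaphthalene-1-carboxylate
Product: 19 methyl (4aS,6R,8aR)-5,5,8a-trimethyl-6-(pivaloyloxy)-2-[(trimethylsilyl)methyl]-4a,5,6,7,8,8a-hexahydronaphthalene-1-carboxylate
Conditions: Me3SiCH2MgCl (1.5 equiv), Pd(PPh3)4 (5 mol %), THF, 0 °C → rt
Reagents that add atoms: (trimethylsilyl)methylmagnesium chloride, C[Si](C)(C)C[Mg]Cl
Why: Kumada–Corriu cross-coupling: oxidative addition of zerovalent palladium into the electron-poor alkenyl triflate and transmetallation with the poorly nucleophilic Me3SiCH2MgCl bring in C12 without attack on the hindered methyl ester or the pivalate.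

Step 11
Reactants: 19 methyl (4aS,6R,8aR)-5,5,8a-trimethyl-6-(pivaloyloxy)-2-[(trimethylsilyl)methyl]-4a,5,6,7,8,8a-hexahydronaphthalene-1-carboxylate
Product: 20 methyl (1R,4aS,6R,8aR)-5,5,8a-trimethyl-2-methylidene-6-(pivaloyloxy)-1,2,4a,5,6,7,8,8a-octahydronaphthalene-1-carboxylate
Conditions: TBAF (1.1 equiv), AcOH (1.2 equiv), THF, −40 → 0 °C
Reagents that add atoms: none
Why: Fluoride-induced desilylation of the γ-silyl enoate releases the ester dienolate regiospecifically, and kinetic α-protonation (deconjugative protonation) from the face opposite the axial C10 methyl gives the exocyclic C8=C12 alkene and the C9–H stereocentre, with the ester equatorial and cis to the C10 methyl.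

Step 12
Reactants: 20 methyl (1R,4aS,6R,8aR)-5,5,8a-trimethyl-2-methylidene-6-(pivaloyloxy)-1,2,4a,5,6,7,8,8a-octahydronaphthalene-1-carboxylate
Product: 21 [(1R,4aS,6R,8aR)-6-hydroxy-5,5,8a-trimethyl-2-methylidene-1,2,4a,5,6,7,8,8a-octahydronaphthalen-1-yl]methanol
Conditions: LiAlH4 (4 equiv), Et2O, 0 °C → rt; then H2O, aq. NaOH
Reagents that add atoms: none
Why: Hydride reduction with LiAlH4 converts the methyl ester into the C11 carbinol and cleaves the pivalate in the same operation; no stereocentre is touched and the unactivated diene is inert to hydride.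

Step 13
Reactants: 21 [(1R,4aS,6R,8aR)-6-hydroxy-5,5,8a-trimethyl-2-methylidene-1,2,4a,5,6,7,8,8a-octahydronaphthalen-1-yl]methanol; 22 umbelliferone (7-hydroxy-2H-chromen-2-one)
Product: 23 7-{[(1R,4aS,6R,8aR)-6-hydroxy-5,5,8a-trimethyl-2-methylidene-1,2,4a,5,6,7,8,8a-octahydronaphthalen-1-yl]methoxy}-2H-chromen-2-one (CNP0259618.4)
Conditions: PPh3 (1.5 equiv), DIAD (1.5 equiv), THF, 0 °C → rt
Reagents that add atoms: none
Why: Mitsunobu etherification: the acidic phenol displaces the oxyphosphonium salt of the primary C11 alcohol, whereas the equatorial C3 alcohol next to quaternary C4 cannot undergo SN2 displacement, so no protecting group is needed and the neutral, cold conditions spare the diene.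

Stereocentres: C3 is set in step 2. C5 and C10 are set in step 8. C9 is set in step 8, erased in step 9 and reset in step 11.

## Compound list

1 | methyl geranate, methyl (2E)-3,7-dimethylocta-2,6-dienoate | COC(=O)/C=C(\C)CCC=C(C)C | starting material
2 | secondary ozonide, methyl (2E)-5-(5,5-dimethyl-1,2,4-trioxolan-3-yl)-3-methylpent-2-enoate | COC(=O)/C=C(\C)CCC1OOC(C)(C)O1 | intermediate
3 | methyl (2E)-3-methyl-6-oxohex-2-enoate | COC(=O)/C=C(\C)CCC=O | intermediate
4 | 3-methylbuta-1,2-diene | CC(C)=C=C | starting material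
5 | methyl (2E,6R)-6-hydroxy-3,7,7-trimethylnona-2,8-dienoate | COC(=O)/C=C(\C)CC[C@@H](O)C(C)(C)C=C | intermediate
6 | methyl (2E,6R)-3,7,7-trimethyl-6-(pivaloyloxy)nona-2,8-dienoate | COC(=O)/C=C(\C)CC[C@@H](OC(=O)C(C)(C)C)C(C)(C)C=C | intermediate
7 | B-alkyl-9-BBN adduct of 6 (boron on the terminal carbon) | COC(=O)/C=C(\C)CC[C@@H](OC(=O)C(C)(C)C)C(C)(C)CCB1C2CCCC1CCC2 | intermediate
8 | methyl (2E,6R)-9-hydroxy-3,7,7-trimethyl-6-(pivaloyloxy)non-2-enoate | COC(=O)/C=C(\C)CC[C@@H](OC(=O)C(C)(C)C)C(C)(C)CCO | intermediate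
9 | (4R,7E)-9-methoxy-3,3,7-trimethyl-9-oxo-4-(pivaloyloxy)non-7-enoic acid | COC(=O)/C=C(\C)CC[C@@H](OC(=O)C(C)(C)C)C(C)(C)CC(=O)O | intermediate
10 | ethoxyacetylene | CCOC#C | starting material
11 | acid chloride of 9 | COC(=O)/C=C(\C)CC[C@@H](OC(=O)C(C)(C)C)C(C)(C)CC(=O)Cl | intermediate
12 | monoalkylketene from 11 | COC(=O)/C=C(\C)CC[C@@H](OC(=O)C(C)(C)C)C(C)(C)C=C=O | intermediate
13 | methyl (2E,6R)-7-(2-ethoxy-4-oxocyclobut-2-en-1-yl)-3,7-dimethyl-6-(pivaloyloxy)oct-2-enoate (ring carbon epimers) | COC(=O)/C=C(\C)CC[C@@H](OC(=O)C(C)(C)C)C(C)(C)C1C(=O)C=C1OCC | intermediate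
14 | methyl (2E,6R)-7-(2-ethoxy-4-hydroxycyclobut-2-en-1-yl)-3,7-dimethyl-6-(pivaloyloxy)oct-2-enoate (ring epimers) | COC(=O)/C=C(\C)CC[C@@H](OC(=O)C(C)(C)C)C(C)(C)C1C(O)C=C1OCC | intermediate
15 | methyl (2E,6R)-3,7-dimethyl-7-(4-oxocyclobut-2-en-1-yl)-6-(pivaloyloxy)oct-2-enoate (ring carbon epimers) | COC(=O)/C=C(\C)CC[C@@H](OC(=O)C(C)(C)C)C(C)(C)C1C=CC1=O | intermediate
16 | (E)-vinylketene, methyl (2E,6R,8E)-3,7,7-trimethyl-11-oxo-6-(pivaloyloxy)undeca-2,8,10-trienoate | COC(=O)/C=C(\C)CC[C@@H](OC(=O)C(C)(C)C)C(C)(C)/C=C/C=C=O | intermediate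
17 | methyl (1S,4aS,6R,8aR)-5,5,8a-trimethyl-2-oxo-6-(pivaloyloxy)-1,2,4a,5,6,7,8,8a-octahydronaphthalene-1-carboxylate | O=C1C=C[C@@H]2C(C)(C)[C@H](OC(=O)C(C)(C)C)CC[C@@]2(C)[C@@H]1C(=O)OC | intermediate
18 | methyl (4aS,6R,8aR)-5,5,8a-trimethyl-6-(pivaloyloxy)-2-{[(trifluoromethyl)sulfonyl]oxy}-4a,5,6,7,8,8a-hexahydronaphthalene-1-carboxylate | FC(F)(F)S(=O)(=O)OC1C=C[C@@H]2C(C)(C)[C@H](OC(=O)C(C)(C)C)CC[C@@]2(C)C=1C(=O)OC | intermediate
19 | methyl (4aS,6R,8aR)-5,5,8a-trimethyl-6-(pivaloyloxy)-2-[(trimethylsilyl)methyl]-4a,5,6,7,8,8a-hexahydronaphthalene-1-carboxylate | C[Si](C)(C)CC1C=C[C@@H]2C(C)(C)[C@H](OC(=O)C(C)(C)C)CC[C@@]2(C)C=1C(=O)OC | intermediate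
20 | methyl (1R,4aS,6R,8aR)-5,5,8a-trimethyl-2-methylidene-6-(pivaloyloxy)-1,2,4a,5,6,7,8,8a-octahydronaphthalene-1-carboxylate | C=C1C=C[C@@H]2C(C)(C)[C@H](OC(=O)C(C)(C)C)CC[C@@]2(C)[C@@H]1C(=O)OC | intermediate
21 | [(1R,4aS,6R,8aR)-6-hydroxy-5,5,8a-trimethyl-2-methylidene-1,2,4a,5,6,7,8,8a-octahydronaphthalen-1-yl]methanol | C=C1C=C[C@@H]2C(C)(C)[C@H](O)CC[C@@]2(C)[C@@H]1CO | intermediate
22 | umbelliferone, 7-hydroxy-2H-chromen-2-one | Oc1ccc2ccc(=O)oc2c1 | starting material
23 | 7-{[(1R,4aS,6R,8aR)-6-hydroxy-5,5,8a-trimethyl-2-methylidene-1,2,4a,5,6,7,8,8a-octahydronaphthalen-1-yl]methoxy}-2H-chromen-2-one | C=C1C=C[C@@H]2C(C)(C)[C@H](O)CC[C@@]2(C)[C@@H]1COc1ccc2ccc(=O)oc2c1 | target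

## Step count and risks

Total step count: 13. Longest linear sequence: 13 steps (from methyl geranate 1).

**1. Step 8.** The cycloaddition onto the β,β-disubstituted enoate may be too slow at the temperature at which the ketene forms, so that ketene oligomerisation takes over. Endo/exo or facial control may also erode.

The fallback uses known chemistry, sets out from 15 and returns at 17. Ring opening and cycloaddition are separated, and the ketene is replaced by its more nucleophilic acetal. Compound 15 is heated in MeOH/PhMe (90 °C, sealed), and the vinylketene is trapped as the β,γ-unsaturated diester dimethyl (2E,6R,8E)-3,7,7-trimethyl-6-(pivaloyloxy)undeca-2,8-dienedioate F1. Selective deprotonation of its doubly activated α-CH2 with LiN(i-Pr)2 (1.0 equiv, THF, −78 °C) and trapping with Me3SiCl should give the vinylketene methyl silyl acetal F2. A thermal intramolecular Diels–Alder reaction of this 1,1-dioxygenated diene (PhMe, 110–150 °C) should give the cycloadduct ketal F3. Dilute HCl in THF then hydrolyses F3 to 17.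

**2. Step 11.** The exocyclic alkene may reconjugate under the basic fluoride medium. Protonation may occur at the γ-carbon, or with poor facial selectivity at C9.

The fallback sets out from 17 and returns at 21, bypassing steps 9–12 by classical carbonyl olefination. Luche reduction of 17 gives the allylic hydroxy ester F4. LiAlH4 then gives the triol F5. TBSCl/imidazole (1 equiv) silylates only the primary alcohol to the mono-silyl ether F6. MnO2 oxidises only the allylic C8 carbinol to the enone F7, whose enolisable C9 prefers the equatorial side chain. Wittig methylenation with excess Ph3P=CH2 (THF, 0 °C) gives the silyl-protected diene F8, and TBAF releases 21.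

**3. Step 13.** Displacement at the β-branched primary carbon next to quaternary C10 may be sluggish. Elimination of the oxyphosphonium salt toward a cross-conjugated triene may compete.

The fallback sets out from 21 and returns at 23. The ether bond is made from the aryl side by palladium-catalysed C–O cross-coupling of the primary alcohol with commercial 7-bromo-2H-chromen-2-one (Pd2(dba)3, RockPhos, Cs2CO3, PhMe, 80 °C). No substitution at C11 is then required, and the hindered C3 alcohol stays out of the coupling. This fallback makes no compound outside the list (F0).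

## Further compounds

F1 | step 8 | dimethyl (2E,6R,8E)-3,7,7-trimethyl-6-(pivaloyloxy)undeca-2,8-dienedioate | COC(=O)/C=C(\C)CC[C@@H](OC(=O)C(C)(C)C)C(C)(C)/C=C/CC(=O)OC
F2 | step 8 | methyl (2E,6R,8E)-11-methoxy-3,7,7-trimethyl-6-(pivaloyloxy)-11-[(trimethylsilyl)oxy]undeca-2,8,10-trienoate | COC(=O)/C=C(\C)CC[C@@H](OC(=O)C(C)(C)C)C(C)(C)/C=C/C=C(OC)O[Si](C)(C)C
F3 | step 8 | methyl (1S,4aS,6R,8aR)-2-methoxy-5,5,8a-trimethyl-6-(pivaloyloxy)-2-[(trimethylsilyl)oxy]-1,2,4a,5,6,7,8,8a-octahydronaphthalene-1-carboxylate (ketal carbon undefined) | COC1(O[Si](C)(C)C)C=C[C@@H]2C(C)(C)[C@H](OC(=O)C(C)(C)C)CC[C@@]2(C)[C@@H]1C(=O)OC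
F4 | step 11 | methyl (1S,4aS,6R,8aR)-2-hydroxy-5,5,8a-trimethyl-6-(pivaloyloxy)-1,2,4a,5,6,7,8,8a-octahydronaphthalene-1-carboxylate (C2 carbinol as formed) | OC1C=C[C@@H]2C(C)(C)[C@H](OC(=O)C(C)(C)C)CC[C@@]2(C)[C@@H]1C(=O)OC
F5 | step 11 | (1R,4aS,6R,8aR)-1-(hydroxymethyl)-5,5,8a-trimethyl-1,2,4a,5,6,7,8,8a-octahydronaphthalene-2,6-diol (C2 carbinol as formed) | OC1C=C[C@@H]2C(C)(C)[C@H](O)CC[C@@]2(C)[C@@H]1CO
F6 | step 11 | (1R,4aS,6R,8aR)-1-{[(tert-butyldimethylsilyl)oxy]methyl}-5,5,8a-trimethyl-1,2,4a,5,6,7,8,8a-octahydronaphthalene-2,6-diol (C2 carbinol as formed) | OC1C=C[C@@H]2C(C)(C)[C@H](O)CC[C@@]2(C)[C@@H]1CO[Si](C)(C)C(C)(C)C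
F7 | step 11 | (1R,4aS,6R,8aR)-1-{[(tert-butyldimethylsilyl)oxy]methyl}-6-hydroxy-5,5,8a-trimethyl-4a,5,6,7,8,8a-hexahydronaphthalen-2(1H)-one | O=C1C=C[C@@H]2C(C)(C)[C@H](O)CC[C@@]2(C)[C@@H]1CO[Si](C)(C)C(C)(C)C
F8 | step 11 | (2R,4aR,5R,8aS)-5-{[(tert-butyldimethylsilyl)oxy]methyl}-1,1,4a-trimethyl-6-methylidene-1,2,3,4,4a,5,6,8a-octahydronaphthalen-2-ol | C=C1C=C[C@@H]2C(C)(C)[C@H](O)CC[C@@]2(C)[C@@H]1CO[Si](C)(C)C(C)(C)C
F0 | step 13 | none | none
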